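**Retrosynthetic overview**

1. The strategy rests on the trans-fused α-methylene-γ-butyrolactone (O–C6, C7, C11=C13, C12=O) on the cyclohexane ring C5–C10: it equals a C6 hydroxyl trans to a C7 ethynyl group plus one CO (C12), so 29 ⇒ bis-silyl ether 28 ⇒ ethynyl alcohol 27 by PdI2/PBu3 cyclocarbonylation (bonds C12–O and C11–C12).
2. 27 ⇒ C6 boronate 26 (C–B to C–OH with retention) ⇒ C8 alcohol 22 + Roche-derived acid 25; the arm C4(=C3)–C15 comes from a CH2CH(OMe)2 chain (hydrolysis, α-methylenation, reduction) and the ethynyl group from a C7 CH2OH via the aldehyde (Ohira–Bestmann).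
3. C6–B and C7–CH2OH arise together by conjugate borylation/formaldehyde aldol on enone 12; C8–OH by reduction of the ketone; the C10 quaternary centre by methyl, then vinyl, conjugate additions anti to C5.
4. Ring order: the cyclohexane ring first (organocatalytic Michael addition of 1 to 2, then aldol condensation, which fixes C5), the lactone ring last.

Key step: step 18

Remark on numbering and assumptions: elemanolide numbering is used throughout (ring C5–C10; C14 methyl and C1=C2 vinyl on C10; arm C4/C3/C15 on C5; α = face of the C10 vinyl group, β = face of the C10 methyl group). Bpin = 4,4,5,5-tetramethyl-1,3,2-dioxaborolan-2-yl, TBS = tert-butyldimethylsilyl. The (S)-prolinol ether is assumed to give the (S)-aldehyde 3, as in related enamine Michael additions; the antipodal catalyst would be used if the opposite sense were found. The C8 ester is installed before the key step, so 27 and 28 carry the acyl side chain at C8.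

**Route**

Step 1
Reactants: 1 4,4-dimethoxybutanal; 2 methyl vinyl ketone
Product: 3 (S)-2-(2,2-dimethoxyethyl)-5-oxohexanal
Conditions: (S)-2-[methoxy(diphenyl)methyl]pyrrolidine (5 mol%), ethyl 3,4-dihydroxybenzoate (20 mol%), neat, 4 °C
Reagents that add atoms: none
Why: Enamine-mediated asymmetric Michael addition of the aldehyde to the enone, in which the bulky diarylmethyl group of the (S)-catalyst shields one face of the E-enamine and should set C5 as S.

Step 2
Reactants: 3 (S)-2-(2,2-dimethoxyethyl)-5-oxohexanal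
Product: 4 (S)-4-(2,2-dimethoxyethyl)cyclohex-2-en-1-one
Conditions: LiOH, i-PrOH, rt
Reagents that add atoms: none
Why: Intramolecular aldol condensation of the methyl ketone onto the aldehyde (Robinson-type closure) forms the cyclohexenone ring, the mild base limiting epimerisation at C5 before closure.

Step 3
Reactants: 4 (S)-4-(2,2-dimethoxyethyl)cyclohex-2-en-1-one
Product: 7 (S)-4-(2,2-dimethoxyethyl)-3-methylcyclohex-2-en-1-one, via lithium enolate 5 (not isolated), via sulfilimine adduct 6 (not isolated)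
Conditions: Me2CuLi (MeLi, CuI), Et2O, −78 → −40 °C; then PhS(Cl)=N-t-Bu, THF, −78 °C → rt
Reagents that add atoms: lithium dimethylcuprate, [Li+].C[Cu-]C
Why: Gilman conjugate addition followed by one-pot Mukaiyama dehydrogenation of the enolate (sulfilimine formation and syn-elimination) re-forms the enone with the methyl group on C10, the transient C10 centre being lost and C5 untouched.

Step 4
Reactants: 7 (S)-4-(2,2-dimethoxyethyl)-3-methylcyclohex-2-en-1-one
Product: 9 (3S,4S)-4-(2,2-dimethoxyethyl)-3-ethenyl-3-methylcyclohexan-1-one, via silyl enol ether 8 (not isolated)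
Conditions: CH2=CHMgBr, CuBr·SMe2 (cat.), Me3SiCl, DMPU, THF, −78 → −40 °C; then K2CO3, MeOH, 0 °C
Reagents that add atoms: vinylmagnesium bromide, C=C[Mg]Br
Why: Copper-catalysed, Me3SiCl-accelerated conjugate addition builds the C10 quaternary centre, the vinyl group entering axially anti to the C5 chain (pseudoaxial to avoid A(1,2) strain with the C10 methyl), so that vinyl is trans and methyl cis to that chain.

Step 5
Reactants: 9 (3S,4S)-4-(2,2-dimethoxyethyl)-3-ethenyl-3-methylcyclohexan-1-one
Product: 12 (4R,5S)-4-(2,2-dimethoxyethyl)-5-ethenyl-5-methylcyclohex-2-en-1-one, via lithium enolate 10 (not isolated), via sulfilimine adduct 11 (not isolated)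
Conditions: LiN(iPr)2, THF, −78 °C; then PhS(Cl)=N-t-Bu, −78 °C → rt
Reagents that add atoms: none
Why: Kinetic deprotonation takes place at C7, away from the neopentyl C9 position, and Mukaiyama dehydrogenation of this enolate can only give the C6=C7 enone because C10 is quaternary.

Step 6
Reactants: 12 (4R,5S)-4-(2,2-dimethoxyethyl)-5-ethenyl-5-methylcyclohex-2-en-1-one
Product: 14 (2R,3R,4R,5S)-4-(2,2-dimethoxyethyl)-5-ethenyl-2-(hydroxymethyl)-5-methyl-3-(Bpin)cyclohexan-1-one, via boron enolate 13 (not isolated)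
Conditions: B2pin2, CuCl (10 mol%), LiOt-Bu (15 mol%), DPEphos, THF/DMSO, rt, no protic additive; then CH2O (gas from paraformaldehyde), −40 → 0 °C; aq. NH4Cl
Reagents that add atoms: bis(pinacolato)diboron, CC1(C)OB(OC1(C)C)B1OC(C)(C)C(C)(C)O1; formaldehyde, C=O
Why: CuCl-catalysed conjugate borylation (boryl–copper syn-addition, boron to C6 anti to the C5 chain) run without a proton source leaves a boron enolate that adds to formaldehyde at C7 trans to the new C–B bond (tandem borylative aldol), C7 being epimerisable and settling equatorial.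

Step 7
Reactants: 14 the 6α-Bpin 7β-hydroxymethyl 8-ketone
Product: 15 5β-(2,2-dimethoxyethyl)-7β-(hydroxymethyl)-10β-methyl-6α-Bpin-10α-vinylcyclohexan-8α-ol
Conditions: SmI2, THF/MeOH, 0 °C
Reagents that add atoms: none
Why: Single-electron (SmI2) reduction through a ketyl chelated by the neighbouring CH2OH is expected to give the more stable equatorial 8α-alcohol, the axial 8β-epimer suffering a 1,3-diaxial contact with the C10 methyl (a hydride would attack opposite that methyl and give the 8β-alcohol).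

Step 8
Reactants: 15 the 8α-hydroxy 7β-hydroxymethyl diol
Product: 16 8α-hydroxy-6α-Bpin-cyclohexane-7β-carbaldehyde (5β-dimethoxyethyl, 10β-methyl, 10α-vinyl)
Conditions: TEMPO (cat.), PhI(OAc)2, CH2Cl2, rt
Reagents that add atoms: none
Why: Oxoammonium (TEMPO) oxidation is selective for the primary alcohol over the hindered secondary C8 hydroxyl and leaves the C–B bond alone.

Step 9
Reactants: 16 the 7β-carbaldehyde; 17 dimethyl (1-diazo-2-oxopropyl)phosphonate
Product: 18 5β-(2,2-dimethoxyethyl)-7β-ethynyl-10β-methyl-6α-Bpin-10α-vinylcyclohexan-8α-ol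
Conditions: K2CO3, MeOH, 0 °C → rt
Reagents that add atoms: dimethyl (1-diazo-2-oxopropyl)phosphonate (17), CC(=O)C(=[N+]=[N-])P(=O)(OC)OC
Why: Ohira–Bestmann (Seyferth–Gilbert) homologation converts the aldehyde into the terminal alkyne under mild carbonate/methanol conditions, C7 staying in its thermodynamically preferred equatorial configuration.

Step 10
Reactants: 18 the 7β-ethynyl 8α-alcohol acetal
Product: 19 2-[(8α-hydroxy-7β-ethynyl-10β-methyl-6α-Bpin-10α-vinylcyclohexan-5β-yl)]acetaldehyde
Conditions: 1 M HCl, THF, rt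
Reagents that add atoms: water, O
Why: Acid-catalysed hydrolysis of the dimethyl acetal, which the alkyl pinacol boronate, the alkyne and the alkenes tolerate and which is run before any silyl group is present.

Step 11
Reactants: 19 the C5 acetaldehyde
Product: 20 2-(8α-hydroxy-7β-ethynyl-10β-methyl-6α-Bpin-10α-vinylcyclohexan-5β-yl)prop-2-enal
Conditions: aq. CH2O (37%), pyrrolidine (10 mol%), EtCO2H (10 mol%), i-PrOH, 45 °C
Reagents that add atoms: formaldehyde, C=O
Why: Amine-catalysed α-methylenation of the aldehyde (Mannich condensation with formaldehyde, then elimination of the amine) installs C3 as the exocyclic methylene.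

Step 12
Reactants: 20 the 2-substituted propenal
Product: 21 5β-(3-hydroxyprop-1-en-2-yl)-7β-ethynyl-10β-methyl-6α-Bpin-10α-vinylcyclohexan-8α-ol
Conditions: NaBH4, CeCl3·7H2O, MeOH, −40 → 0 °C
Reagents that add atoms: none
Why: Luche reduction gives clean 1,2-reduction of the enal to the allylic alcohol C15–OH.

Step 13
Reactants: 21 the 8α,15-diol
Product: 22 5β-[3-(TBS-oxy)prop-1-en-2-yl]-7β-ethynyl-10β-methyl-6α-Bpin-10α-vinylcyclohexan-8α-ol
Conditions: TBSCl, imidazole, CH2Cl2, 0 °C
Reagents that add atoms: tert-butyldimethylsilyl chloride, CC(C)(C)[Si](C)(C)Cl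
Why: Silylation with TBSCl is selective for the primary allylic C15 hydroxyl over the hindered secondary C8 hydroxyl.

Step 14
Reactants: 23 methyl (R)-3-hydroxy-2-methylpropanoate (Roche ester)
Product: 24 methyl (R)-3-(TBS-oxy)-2-methylpropanoate
Conditions: TBSCl, imidazole, DMF, rt
Reagents that add atoms: tert-butyldimethylsilyl chloride, CC(C)(C)[Si](C)(C)Cl
Why: Standard silyl ether formation on the primary alcohol, the stereocentre not being involved.

Step 15
Reactants: 24 methyl (R)-3-(TBS-oxy)-2-methylpropanoate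
Product: 25 (R)-3-(TBS-oxy)-2-methylpropanoic acid
Conditions: LiOH, THF/MeOH/H2O, 0 °C → rt; then 1 M HCl to pH 4
Reagents that add atoms: lithium hydroxide, [Li+].[OH-]
Why: Saponification of the methyl ester under mild LiOH conditions that should leave the α-stereocentre and the β-silyloxy group intact.

Step 16
Reactants: 22 the 8α-alcohol with C15 TBS ether; 25 (R)-3-(TBS-oxy)-2-methylpropanoic acid
Product: 26 8α-[(R)-3-(TBS-oxy)-2-methylpropanoyloxy] 6α-Bpin 7β-ethynyl C15 TBS ether
Conditions: DCC, DMAP, CH2Cl2, 0 °C → rt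
Reagents that add atoms: none
Why: Steglich esterification (carbodiimide activation, DMAP acyl transfer) of the only free hydroxyl, with retention at C8 because the C8–O bond is not broken.

Step 17
Reactants: 26 the C8 ester C6 boronate
Product: 27 8α-[(R)-3-(TBS-oxy)-2-methylpropanoyloxy]-7β-ethynyl-15-(TBS-oxy) cyclohexan-6α-ol (key-step precursor)
Conditions: NaBO3·4H2O, THF/H2O, rt
Reagents that add atoms: sodium perborate, [Na+].[O-]OB=O
Why: Perborate oxidation of the secondary alkyl boronate proceeds by 1,2-migration of C6 from boron to oxygen with retention, giving the 6α-alcohol under conditions that spare the alkenes, the alkyne, the ester and the silyl ethers.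

Step 18
Reactants: 27 the trans 7-ethynyl 6-hydroxy cyclohexane
Product: 28 bis-TBS ether of the target (8α-acyloxy-15-silyloxy elema-1,3,11(13)-trien-12,6α-olide)
Conditions: PdI2 (5 mol%), PBu3 (10 mol%), CO (7 bar), MeCN, 75 °C
Reagents that add atoms: carbon monoxide, [C-]#[O+]
Why: Divalent palladium (PdI2/PBu3) takes up CO and the C6 hydroxyl to give an alkoxycarbonyl–palladium species, which inserts the C7 ethynyl group in a syn fashion so that C12 bonds to the internal alkyne carbon C11 and palladium sits on C13; protonolysis of the alkenyl–palladium bond by the HI set free releases the exocyclic C11=C13 methylene and returns the catalyst. The closest known reaction type is the PdI2/PBu3-catalysed cyclocarbonylation of 2-ethynyl alcohols to α-methylene-γ-butyrolactones, documented for trans-2-ethynylcyclohexanol giving the trans-fused lactone. The lactone ring (O, C12, C11, C7, C6) closes in a 5-exo-dig mode with respect to the triple bond, the tether excluding acyl delivery to the terminal carbon. No stereocentre is created; C6 and C7 keep their trans-diequatorial arrangement, which holds the C6 oxygen and the alkyne within bonding distance. The step needs chemoselectivity for the alkyne over the C1=C2 vinyl and C3=C4 propenyl groups and a single free hydroxyl: the first follows from the tethered five-ring insertion being much faster than any untethered alkene insertion, the second from the C8 ester and both silyl ethers already being in place.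

Step 19
Reactants: 28 the bis-TBS lactone
Product: 29 CNP0133858.1, 8α-[(R)-3-hydroxy-2-methylpropanoyloxy]-15-hydroxyelema-1,3,11(13)-trien-12,6α-olide
Conditions: HF·pyridine, pyridine, THF, 0 °C → rt
Reagents that add atoms: none
Why: Fluoride-mediated cleavage of both primary TBS ethers under buffered, weakly acidic conditions that avoid acyl migration and conjugate addition to the α-methylene lactone.

**Compound list**

1 | 4,4-dimethoxybutanal | COC(OC)CCC=O | starting material
2 | methyl vinyl ketone | CC(=O)C=C | starting material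
3 | (S)-2-(2,2-dimethoxyethyl)-5-oxohexanal | O=C[C@H](CC(OC)OC)CCC(C)=O | intermediate
4 | (S)-4-(2,2-dimethoxyethyl)cyclohex-2-en-1-one | O=C1C=C[C@H](CC(OC)OC)CC1 | intermediate
5 | lithium (3S,4S)-4-(2,2-dimethoxyethyl)-3-methylcyclohex-1-en-1-olate (not isolated) | [Li]OC1=C[C@@H](C)[C@H](CC(OC)OC)CC1 | intermediate
6 | 2-(N-tert-butyl-S-phenylsulfilimidoyl) adduct of trans-4-(2,2-dimethoxyethyl)-3-methylcyclohexanone, epimers at C2 and sulfur (not isolated) | O=C1C(S(=NC(C)(C)C)c2ccccc2)[C@@H](C)[C@H](CC(OC)OC)CC1 | intermediate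
7 | (S)-4-(2,2-dimethoxyethyl)-3-methylcyclohex-2-en-1-one | O=C1C=C(C)[C@H](CC(OC)OC)CC1 | intermediate
8 | trimethylsilyl enol ether of 9, C8=C9 enol ether (not isolated) | C=C[C@]1(C)C=C(O[Si](C)(C)C)CC[C@H]1CC(OC)OC | intermediate
9 | (3S,4S)-4-(2,2-dimethoxyethyl)-3-ethenyl-3-methylcyclohexan-1-one | C=C[C@]1(C)CC(=O)CC[C@H]1CC(OC)OC | intermediate
10 | kinetic lithium enolate of 9, C7=C8 enolate (not isolated) | C=C[C@]1(C)CC(O[Li])=CC[C@H]1CC(OC)OC | intermediate
11 | C7 N-tert-butyl-S-phenylsulfilimine adduct of 9, epimers at C7 and sulfur (not isolated) | C=C[C@]1(C)CC(=O)C(S(=NC(C)(C)C)c2ccccc2)C[C@H]1CC(OC)OC | intermediate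
12 | (4R,5S)-4-(2,2-dimethoxyethyl)-5-ethenyl-5-methylcyclohex-2-en-1-one | C=C[C@]1(C)CC(=O)C=C[C@H]1CC(OC)OC | intermediate
13 | boron enolate, C8 O-Bpin C7=C8 enolate with 6α-Bpin (not isolated) | C=C[C@]1(C)CC(OB2OC(C)(C)C(C)(C)O2)=C[C@H](B3OC(C)(C)C(C)(C)O3)[C@H]1CC(OC)OC | intermediate
14 | (2R,3R,4R,5S)-4-(2,2-dimethoxyethyl)-5-ethenyl-2-(hydroxymethyl)-5-methyl-3-(Bpin)cyclohexan-1-one (6α-Bpin, 7β-CH2OH, 8-oxo) | C=C[C@]1(C)CC(=O)[C@@H](CO)[C@H](B2OC(C)(C)C(C)(C)O2)[C@H]1CC(OC)OC | intermediate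
15 | 5β-(2,2-dimethoxyethyl)-7β-(hydroxymethyl)-10β-methyl-6α-Bpin-10α-vinylcyclohexan-8α-ol | C=C[C@]1(C)C[C@H](O)[C@@H](CO)[C@H](B2OC(C)(C)C(C)(C)O2)[C@H]1CC(OC)OC | intermediate
16 | 8α-hydroxy-5β-(2,2-dimethoxyethyl)-10β-methyl-6α-Bpin-10α-vinylcyclohexane-7β-carbaldehyde | C=C[C@]1(C)C[C@H](O)[C@@H](C=O)[C@H](B2OC(C)(C)C(C)(C)O2)[C@H]1CC(OC)OC | intermediate
17 | dimethyl (1-diazo-2-oxopropyl)phosphonate | CC(=O)C(=[N+]=[N-])P(=O)(OC)OC | starting material
18 | 5β-(2,2-dimethoxyethyl)-7β-ethynyl-10β-methyl-6α-Bpin-10α-vinylcyclohexan-8α-ol | C=C[C@]1(C)C[C@H](O)[C@@H](C#C)[C@H](B2OC(C)(C)C(C)(C)O2)[C@H]1CC(OC)OC | intermediate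
19 | 2-(7β-ethynyl-8α-hydroxy-10β-methyl-6α-Bpin-10α-vinylcyclohexan-5β-yl)acetaldehyde | C=C[C@]1(C)C[C@H](O)[C@@H](C#C)[C@H](B2OC(C)(C)C(C)(C)O2)[C@H]1CC=O | intermediate
20 | 2-(7β-ethynyl-8α-hydroxy-10β-methyl-6α-Bpin-10α-vinylcyclohexan-5β-yl)prop-2-enal | C=C[C@]1(C)C[C@H](O)[C@@H](C#C)[C@H](B2OC(C)(C)C(C)(C)O2)[C@H]1C(=C)C=O | intermediate
21 | 7β-ethynyl-5β-(3-hydroxyprop-1-en-2-yl)-10β-methyl-6α-Bpin-10α-vinylcyclohexan-8α-ol | C=C[C@]1(C)C[C@H](O)[C@@H](C#C)[C@H](B2OC(C)(C)C(C)(C)O2)[C@H]1C(=C)CO | intermediate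
22 | 7β-ethynyl-5β-[3-(TBS-oxy)prop-1-en-2-yl]-10β-methyl-6α-Bpin-10α-vinylcyclohexan-8α-ol | C=C[C@]1(C)C[C@H](O)[C@@H](C#C)[C@H](B2OC(C)(C)C(C)(C)O2)[C@H]1C(=C)CO[Si](C)(C)C(C)(C)C | intermediate
23 | methyl (R)-3-hydroxy-2-methylpropanoate (Roche ester) | COC(=O)[C@H](C)CO | starting material
24 | methyl (R)-3-(TBS-oxy)-2-methylpropanoate | COC(=O)[C@H](C)CO[Si](C)(C)C(C)(C)C | intermediate
25 | (R)-3-(TBS-oxy)-2-methylpropanoic acid | OC(=O)[C@H](C)CO[Si](C)(C)C(C)(C)C | intermediate
26 | 8α-[(R)-3-(TBS-oxy)-2-methylpropanoyloxy]-7β-ethynyl-6α-Bpin-15-(TBS-oxy) compound | C=C[C@]1(C)C[C@H](OC(=O)[C@H](C)CO[Si](C)(C)C(C)(C)C)[C@@H](C#C)[C@H](B2OC(C)(C)C(C)(C)O2)[C@H]1C(=C)CO[Si](C)(C)C(C)(C)C | intermediate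
27 | key-step precursor: 8α-[(R)-3-(TBS-oxy)-2-methylpropanoyloxy]-7β-ethynyl-15-(TBS-oxy)-10β-methyl-10α-vinylcyclohexan-6α-ol | C=C[C@]1(C)C[C@H](OC(=O)[C@H](C)CO[Si](C)(C)C(C)(C)C)[C@@H](C#C)[C@H](O)[C@H]1C(=C)CO[Si](C)(C)C(C)(C)C | intermediate
28 | bis-TBS ether of the target α-methylene lactone | C=C[C@]1(C)C[C@H](OC(=O)[C@H](C)CO[Si](C)(C)C(C)(C)C)[C@H]2C(=C)C(=O)O[C@@H]2[C@H]1C(=C)CO[Si](C)(C)C(C)(C)C | intermediate
29 | CNP0133858.1, 8α-[(R)-3-hydroxy-2-methylpropanoyloxy]-15-hydroxyelema-1,3,11(13)-trien-12,6α-olide | C=C[C@]1(C)C[C@H](OC(=O)[C@H](C)CO)[C@H]2C(=C)C(=O)O[C@@H]2[C@H]1C(=C)CO | target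

**Step count**

Total: 19 steps. Longest linear sequence: 17 steps (steps 1–13 and 16–19); steps 14–15 prepare acid 25.

**Steps most likely to fail**

1. Step 18 (cyclocarbonylation). Formation of the alkoxycarbonyl–palladium species at the hindered C6 hydroxyl may be slow, so that alkyne oligomerisation or untethered carbonylation competes, and PBu3 may add reversibly to the α-methylene lactone at 75 °C. Fallback, setting out from 27 and coming back at 28: the C6 hydroxyl is converted with COCl2 and pyridine into the chloroformate F1 and then with PhSeH and pyridine into the Se-phenyl selenocarbonate F2. Bu3SnH and AIBN in benzene at 80 °C then generate the alkoxycarbonyl radical, which adds 5-exo-dig to the alkyne; the alkenyl radical is reduced by the stannane to give 28.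

2. Step 6 (borylative aldol). The pinacol boron enolate may be protonated or may add too slowly to formaldehyde, formaldehyde may polymerise, and the β-hydroxy ketone may dehydrate or undergo retro-aldol cleavage on work-up. Fallback, setting out from 12 and coming back at 14: protic conjugate borylation (B2pin2, CuCl, NaOt-Bu, DPEphos, MeOH, THF) gives the β-boryl ketone F3. LiN(iPr)2 at −78 °C then forms the kinetic C7 lithium enolate F4, which is hydroxymethylated with gaseous formaldehyde to give 14.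

3. Step 7 (C8 reduction). Facial selectivity may be poor: delivery of hydrogen to the face next to the axial C10 methyl may be too slow, and the axial 8β-alcohol then forms. Fallback, setting out from 14 and coming back at 18: LiBH(s-Bu)3 reduces from the open α-face to the 8β-alcohol F5; TEMPO/PhI(OAc)2 gives the 8β-hydroxy aldehyde F6 and reagent 17 the 8β-alkynol F7. Mitsunobu reaction with 4-nitrobenzoic acid (PPh3, DIAD) inverts C8 to the 8α 4-nitrobenzoate F8, and K2CO3 in MeOH releases 18.

**Further compounds**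

F1 | step 18 | C6 chloroformate of 27 | C=C[C@]1(C)C[C@H](OC(=O)[C@H](C)CO[Si](C)(C)C(C)(C)C)[C@@H](C#C)[C@H](OC(Cl)=O)[C@H]1C(=C)CO[Si](C)(C)C(C)(C)C
F2 | step 18 | C6 Se-phenyl selenocarbonate of 27 | C=C[C@]1(C)C[C@H](OC(=O)[C@H](C)CO[Si](C)(C)C(C)(C)C)[C@@H](C#C)[C@H](OC(=O)[Se]c2ccccc2)[C@H]1C(=C)CO[Si](C)(C)C(C)(C)C
F3 | step 6 | 6α-Bpin ketone: 4-(2,2-dimethoxyethyl)-5-ethenyl-5-methyl-3-(Bpin)cyclohexan-1-one | C=C[C@]1(C)CC(=O)C[C@H](B2OC(C)(C)C(C)(C)O2)[C@H]1CC(OC)OC
F4 | step 6 | kinetic C7 lithium enolate of F3 | C=C[C@]1(C)CC(O[Li])=C[C@H](B2OC(C)(C)C(C)(C)O2)[C@H]1CC(OC)OC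
F5 | step 7 | 8β-epimer of 15 | C=C[C@]1(C)C[C@@H](O)[C@@H](CO)[C@H](B2OC(C)(C)C(C)(C)O2)[C@H]1CC(OC)OC
F6 | step 7 | 8β-epimer of 16 | C=C[C@]1(C)C[C@@H](O)[C@@H](C=O)[C@H](B2OC(C)(C)C(C)(C)O2)[C@H]1CC(OC)OC
F7 | step 7 | 8β-epimer of 18 | C=C[C@]1(C)C[C@@H](O)[C@@H](C#C)[C@H](B2OC(C)(C)C(C)(C)O2)[C@H]1CC(OC)OC
F8 | step 7 | 8α 4-nitrobenzoate of 18 | C=C[C@]1(C)C[C@H](OC(=O)c2ccc(cc2)[N+](=O)[O-])[C@@H](C#C)[C@H](B2OC(C)(C)C(C)(C)O2)[C@H]1CC(OC)OC
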